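Units are numbered 1 to 4 from the top: epicatechin-(4β→6)-epiafzelechin-(4β→8)-epicatechin-(4β→6)-epicatechin. Everything rests on disconnecting C4–C4a of unit 1. The feature exploited is the bond from C4 of unit 1 to C6 of unit 2: C6 lies between O5 and O7 of ring A of unit 2, so that ring stabilizes a cation at C4, while ring A of unit 1 is a symmetric 3,5-dioxygenated phenyl ether. The precursor is an acyclic C4 carbinol with C2 and C3 set; acid ionizes it and the ether ring closes ring C of unit 1, fixing the 4→6 regiochemistry and the 4β centre in one operation. Unit 2 is grown on the freed phenol; units 3 and 4 come from (−)-epicatechin.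

Key step: step 13

Assumption: the C4 epimers of carbinol 20 and of methyl ether 36 are carried as mixtures, because C4 is ionized in the step that follows each of them; O3 of units 1 and 2 is benzylated, O3 of units 3 and 4 stays free; methyl (R)-glycerate and 4-(benzyloxy)phenylmagnesium bromide (THF solution) are taken as purchased.

Step 1
Reactants: 1 (S)-4-benzyloxazolidin-2-one; 2 (benzyloxy)acetyl chloride
Product: 4 (S)-4-benzyl-3-[(benzyloxy)acetyl]oxazolidin-2-one, via lithium oxazolidinonide 3 (not isolated)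
Conditions: n-BuLi, THF, −78 °C; then 2, −78 to 0 °C
Reagents that add atoms: none
Why: N-acylation of the lithiated oxazolidinone by the acid chloride loads the glycolate on the auxiliary and creates no stereocenter.

Step 2
Reactants: 4 (S)-4-benzyl-3-[(benzyloxy)acetyl]oxazolidin-2-one; 5 3,4-bis(benzyloxy)benzaldehyde
Product: 7 (S)-4-benzyl-3-{(2S,3R)-2-(benzyloxy)-3-[3,4-bis(benzyloxy)phenyl]-3-hydroxypropanoyl}oxazolidin-2-one, via dibutylboron enolate 6 (not isolated)
Conditions: Bu2BOTf, Et3N, CH2Cl2, −78 to 0 °C; then 5, −78 to 0 °C; pH 7 buffer, MeOH, H2O2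
Reagents that add atoms: none
Why: Evans syn aldol reaction, in which the Z boron enolate adds through a chair transition state on the face remote from the benzyl group of the auxiliary, so the (2S,3R) syn pair that becomes C3 and C2 of unit 1 is set and the 3-O-benzyl group is in place without any diol differentiation.

Step 3
Reactants: 7 aldol adduct
Product: 8 (1R,2R)-2-(benzyloxy)-1-[3,4-bis(benzyloxy)phenyl]propane-1,3-diol
Conditions: LiBH4, MeOH (1 equiv), THF, 0 °C
Reagents that add atoms: none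
Why: Reductive cleavage of the N-acyloxazolidinone by LiBH4 should give the primary alcohol and release the auxiliary without touching either stereocenter.

Step 4
Reactants: 8 diol
Product: 9 (1R,2R)-2-(benzyloxy)-1-[3,4-bis(benzyloxy)phenyl]-3-[(tert-butyldiphenylsilyl)oxy]propan-1-ol
Conditions: TBDPSCl, imidazole, CH2Cl2, 0 °C
Reagents that add atoms: tert-butyl(chloro)diphenylsilane, CC(C)(C)[Si](Cl)(c1ccccc1)c1ccccc1
Why: Silylation with the bulky chlorosilane is selective for the primary hydroxyl, which leaves only the benzylic hydroxyl free and gives a carbonyl-free substrate that cannot undergo retro-aldol cleavage or epimerization under the basic arylation conditions.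

Step 5
Reactants: 10 5-iodobenzene-1,3-diol
Product: 11 1,3-bis(benzyloxy)-5-iodobenzene
Conditions: BnBr, K2CO3, DMF, rt
Reagents that add atoms: benzyl bromide, BrCc1ccccc1
Why: Williamson etherification of both phenols gives the symmetric aryl iodide that becomes ring A of unit 1.

Step 6
Reactants: 9 silyl-protected benzylic alcohol; 11 1,3-bis(benzyloxy)-5-iodobenzene
Product: 12 tert-butyl{(2R,3R)-2-(benzyloxy)-3-[3,4-bis(benzyloxy)phenyl]-3-[3,5-bis(benzyloxy)phenoxy]propoxy}diphenylsilane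
Conditions: CuI (10 mol%), 3,4,7,8-tetramethyl-1,10-phenanthroline (20 mol%), Cs2CO3, 11 (2 equiv), toluene, 110 °C
Reagents that add atoms: none
Why: Ullmann-type C–O coupling at monovalent copper arylates the secondary alkoxide on oxygen, so the benzylic C–O bond is never broken and the configuration of the future C2 is retained.

Step 7
Reactants: 12 aryl ether
Product: 13 (2R,3R)-2-(benzyloxy)-3-[3,4-bis(benzyloxy)phenyl]-3-[3,5-bis(benzyloxy)phenoxy]propan-1-ol
Conditions: TBAF, THF, 0 °C to rt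
Reagents that add atoms: none
Why: Fluoride-mediated desilylation frees the primary alcohol and leaves the benzyl and aryl ethers untouched.

Step 8
Reactants: 13 primary alcohol
Product: 14 (2S,3R)-2-(benzyloxy)-3-[3,4-bis(benzyloxy)phenyl]-3-[3,5-bis(benzyloxy)phenoxy]propanal
Conditions: Dess–Martin periodinane, NaHCO3, CH2Cl2, 0 °C to rt; used crude
Reagents that add atoms: none
Why: Dess–Martin oxidation under buffered, amine-free conditions should give the α-alkoxy aldehyde without epimerization at C3 and without β-elimination of the aryloxy group.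

Step 9
Reactants: 15 phloroglucinol
Product: 16 5-[(triisopropylsilyl)oxy]benzene-1,3-diol
Conditions: 15 (3 equiv), TIPSCl, imidazole, DMF, 0 °C to rt
Reagents that add atoms: chlorotriisopropylsilane, CC(C)[Si](Cl)(C(C)C)C(C)C
Why: The three hydroxyls are equivalent, so statistical silylation with the triol in excess can only give the one mono-ether, which marks the oxygen that later becomes O1 of unit 2.

Step 10
Reactants: 16 mono-silyl ether
Product: 17 2-iodo-5-[(triisopropylsilyl)oxy]benzene-1,3-diol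
Conditions: I2 (1 equiv), NaHCO3, THF/H2O, 0 °C
Reagents that add atoms: iodine, II
Why: Electrophilic iodination of resorcinols with iodine and aqueous hydrogen carbonate goes to the carbon between the two hydroxyls, which here is also the only ring carbon not next to the bulky silyl ether, so the later metalation site is fixed without directed lithiation of benzyl ethers.

Step 11
Reactants: 17 iodoresorcinol
Product: 18 [3,5-bis(benzyloxy)-4-iodophenoxy]triisopropylsilane
Conditions: BnBr, K2CO3, DMF, rt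
Reagents that add atoms: benzyl bromide, BrCc1ccccc1
Why: Williamson benzylation of the two phenols that flank iodine proceeds under mild carbonate conditions that the aryl triisopropylsilyl ether should survive.

Step 12
Reactants: 18 aryl iodide; 14 aldehyde
Product: 20 (2R,3R)-2-(benzyloxy)-3-[3,4-bis(benzyloxy)phenyl]-3-[3,5-bis(benzyloxy)phenoxy]-1-{2,6-bis(benzyloxy)-4-[(triisopropylsilyl)oxy]phenyl}propan-1-ol (both C1 epimers), via aryllithium 19 (not isolated)
Conditions: n-BuLi, THF, −78 °C; then 14, −78 °C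
Reagents that add atoms: none
Why: Iodine–lithium exchange at −78 °C is faster than deprotonation of the benzyl ethers and places lithium exactly between the two benzyloxy groups, and 1,2-addition to the aldehyde forms the C4–C6 interflavan bond; the carbinol epimers are irrelevant because C4 is ionized next.

Step 13
Reactants: 20 carbinol (epimers)
Product: 22 3,5,7,3',4'-penta-O-benzyl-4β-{2,6-bis(benzyloxy)-4-[(triisopropylsilyl)oxy]phenyl}-(−)-epicatechin, (2R,3R,4S), via benzylic cation 21 (not isolated)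
Conditions: BF3·OEt2 (0.2 equiv), CH2Cl2, −78 to −20 °C
Reagents that add atoms: none
Why: The Lewis acid ionizes the carbinol to cation 21, a protonated para-quinone methide whose charge is shared by O5, O7 and the silyloxy oxygen of the future ring A of unit 2, so C4–OH leaves far more readily than the aryl ether at C2. One of the two equivalent carbons ortho to the ether oxygen of the 3,5-bis(benzyloxy)phenoxy ring attacks C4 in a six-membered Friedel–Crafts closure (6-exo-trig at the cationic carbon), which forms C4–C4a and ring C of unit 1; the closest known reaction type is the acid-mediated cyclization of benzylic cations onto aryl ethers to give chromans, together with the capture of flavan C4 cations by phloroglucinol-type arenes. Because the two ortho carbons are equivalent only one chroman can form, and the catechol ring, which is less nucleophilic and could only close a five-membered ring, should not compete. The new C4 stereocenter is controlled by C2 and C3: in the half-chair leading to ring C the ring on C2 sits equatorial and O3 axial, and placing the large aryl group of C4 pseudo-axial on the face opposite O3 keeps it clear of the benzyloxy group on C5, so the 3,4-trans (4β) product is expected. Both carbinol epimers give the same planar cation, and since the closure can reopen under acid the more stable 4β isomer should accumulate. The step needs chemoselective ionization at C4, secured by the three oxygens of the aryl group, and a low temperature with only catalytic acid so that loss of the C3 proton to an enol ether stays slow.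

Step 14
Reactants: 22 silyl ether
Product: 23 3,5,7,3',4'-penta-O-benzyl-4β-[2,6-bis(benzyloxy)-4-hydroxyphenyl]-(−)-epicatechin
Conditions: TBAF, THF, 0 °C
Reagents that add atoms: none
Why: Fluoride cleaves the aryl silyl ether and frees the single phenol, whose two ortho carbons are equivalent, as the future O1 of unit 2.

Step 15
Reactants: 24 methyl (R)-2,3-dihydroxypropanoate (methyl (R)-glycerate)
Product: 25 methyl (R)-3-[(tert-butyldiphenylsilyl)oxy]-2-hydroxypropanoate
Conditions: TBDPSCl (1.05 equiv), imidazole, CH2Cl2, 0 °C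
Reagents that add atoms: tert-butyl(chloro)diphenylsilane, CC(C)(C)[Si](Cl)(c1ccccc1)c1ccccc1
Why: Silylation with the bulky chlorosilane is selective for the primary hydroxyl of the chiral-pool diol, whose single stereocenter becomes C3 of unit 2 and is not involved.

Step 16
Reactants: 25 α-hydroxy ester
Product: 26 methyl (R)-2-(benzyloxy)-3-[(tert-butyldiphenylsilyl)oxy]propanoate
Conditions: benzyl 2,2,2-trichloroacetimidate (1.5 equiv), TfOH (5 mol%), CH2Cl2/cyclohexane, 0 °C to rt
Reagents that add atoms: benzyl 2,2,2-trichloroacetimidate, ClC(Cl)(Cl)C(=N)OCc1ccccc1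
Why: Acid-catalysed O-benzylation with the trichloroacetimidate alkylates the α-hydroxy ester on oxygen without any base, so the α-stereocenter cannot epimerize and the silyl ether cannot migrate.

Step 17
Reactants: 26 benzyl ether
Product: 27 (R)-2-(benzyloxy)-3-[(tert-butyldiphenylsilyl)oxy]-N-methoxy-N-methylpropanamide
Conditions: MeNH(OMe)·HCl (1.5 equiv), i-PrMgCl (3 equiv), THF, −20 °C
Reagents that add atoms: N,O-dimethylhydroxylamine hydrochloride, Cl.CNOC
Why: Aminolysis of the ester by the chloromagnesium amide formed in the flask gives the Weinreb amide at a temperature where acyl substitution is faster than enolization of the α-alkoxy ester.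

Step 18
Reactants: 27 Weinreb amide; 28 4-(benzyloxy)phenylmagnesium bromide
Product: 30 (R)-2-(benzyloxy)-1-[4-(benzyloxy)phenyl]-3-[(tert-butyldiphenylsilyl)oxy]propan-1-one, via magnesium hemiaminal chelate 29 (not isolated)
Conditions: 28 (1.3 equiv, THF solution), THF, −20 to 0 °C; cold aq NH4Cl; used at once
Reagents that add atoms: none
Why: Weinreb ketone synthesis, in which the N-methoxy chelate 29 holds the tetrahedral adduct until the cold quench, so only one aryl group adds and the enolizable α-benzyloxy ketone is never exposed to the basic reagent.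

Step 19
Reactants: 30 ketone
Product: 31 (1S,2R)-2-(benzyloxy)-1-[4-(benzyloxy)phenyl]-3-[(tert-butyldiphenylsilyl)oxy]propan-1-ol
Conditions: Zn(BH4)2, Et2O, −30 to 0 °C
Reagents that add atoms: none
Why: Chelation-controlled reduction (Cram chelate model), in which divalent zinc bridges the carbonyl oxygen and the α-benzyloxy oxygen and hydride enters the carbonyl face on the side of the α-hydrogen, should give the 1,2-anti (1S) carbinol that the invertive etherification of the next step requires.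

Step 20
Reactants: 23 phenol; 31 anti alcohol
Product: 32 ether of 23 that carries on the phenolic oxygen the (1R,2R)-2-(benzyloxy)-1-[4-(benzyloxy)phenyl]-3-[(tert-butyldiphenylsilyl)oxy]propyl group
Conditions: 31 (1.5 equiv), PPh3, DIAD, toluene, 0 °C to rt
Reagents that add atoms: none
Why: Mitsunobu etherification lets the unhindered phenol displace the activated benzylic alcohol with inversion, which turns the (1S) carbinol into the (R)-configured C2 of unit 2 and forms the O1–C2 bond only at the one free phenol.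

Step 21
Reactants: 32 silyl ether
Product: 33 the corresponding primary alcohol, (2R,3R)-3-aryloxy-2-(benzyloxy)-3-[4-(benzyloxy)phenyl]propan-1-ol (aryl = ring A of unit 2 bonded to unit 1)
Conditions: TBAF, THF, 0 °C to rt
Reagents that add atoms: none
Why: Fluoride removes the only silyl group left and leaves all benzyl ethers in place.

Step 22
Reactants: 33 primary alcohol
Product: 34 the corresponding aldehyde, (2S,3R)-3-aryloxy-2-(benzyloxy)-3-[4-(benzyloxy)phenyl]propanal
Conditions: Dess–Martin periodinane, NaHCO3, CH2Cl2, 0 °C to rt; used crude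
Reagents that add atoms: none
Why: Buffered Dess–Martin oxidation should give the aldehyde without epimerization at C3 or β-elimination of the aryloxy group.

Step 23
Reactants: 34 aldehyde
Product: 36 3,5,7,3',4'-penta-O-benzylepicatechin-(4β→6)-(3,5,7,4'-tetra-O-benzyl-4-methoxyepiafzelechin) (C4 epimers of the lower unit), via dimethyl acetal 35 (not isolated)
Conditions: CSA (20 mol%), MeOH/CH2Cl2 (1:3), 0 to 40 °C
Reagents that add atoms: methanol, CO
Why: Acid turns the aldehyde into its acetal and then into an oxocarbenium ion, which one of the two equivalent carbons ortho to the ether oxygen of the trioxygenated ring attacks in an intramolecular Friedel–Crafts alkylation of the kind that closes 3-aryloxypropanal acetals to 4-alkoxychromans (C4–C4a of unit 2), while the excess methanol holds C4 as the methyl ether and suppresses intermolecular condensation.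

Step 24
Reactants: 37 (−)-epicatechin
Product: 38 5,7,3',4'-tetra-O-benzyl-(−)-epicatechin
Conditions: BnBr, K2CO3, DMF, rt
Reagents that add atoms: benzyl bromide, BrCc1ccccc1
Why: Williamson etherification with carbonate benzylates the four phenols and leaves the much less acidic 3-hydroxyl free.

Step 25
Reactants: 38 tetra-O-benzylepicatechin
Product: 39 4β-(2-ethoxyethoxy)-5,7,3',4'-tetra-O-benzyl-(−)-epicatechin
Conditions: DDQ, 2-ethoxyethanol, CH2Cl2, rt
Reagents that add atoms: 2-ethoxyethanol, CCOCCO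
Why: DDQ abstracts hydride from the benzylic C4 of the electron-rich flavan and the alcohol adds to the cation anti to the 3-hydroxyl group, which gives the 4β ether.

Step 26
Reactants: 39 4β-(2-ethoxyethoxy) ether
Product: 40 4β-[(2,6-dimethylphenyl)sulfanyl]-5,7,3',4'-tetra-O-benzyl-(−)-epicatechin
Conditions: 2,6-dimethylbenzenethiol (3 equiv), BF3·OEt2 (0.1 equiv), CH2Cl2, −78 to −30 °C
Reagents that add atoms: 2,6-dimethylbenzenethiol, Cc1cccc(C)c1S
Why: Lewis acid-mediated SN1 exchange of the thiolysis type captures the C4 cation with the thiol anti to O3, and the hindered aryl thioether that results is inert to hard Lewis acids and serves as the latent leaving group of unit 3.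

Step 27
Reactants: 36 4-methoxy dimer; 40 thioether nucleophile
Product: 41 3,5,7,3',4'-penta-O-benzylepicatechin-(4β→6)-3,5,7,4'-tetra-O-benzylepiafzelechin-(4β→8)-{4β-[(2,6-dimethylphenyl)sulfanyl]-5,7,3',4'-tetra-O-benzylepicatechin}
Conditions: 40 (4 equiv), TMSOTf (0.2 equiv), CH2Cl2, −78 to −40 °C
Reagents that add atoms: none
Why: Lewis acid-mediated Friedel–Crafts flavan coupling, in which loss of the methoxy group leaves C4 of unit 2 electrophilic and C8 of the nucleophile, the more reactive of its two free ring A carbons, attacks anti to the axial 3-benzyloxy group to give the 3,4-trans (4β→8) bond, while the excess of nucleophile suppresses self-condensation.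

Step 28
Reactants: 38 tetra-O-benzylepicatechin
Product: 42 8-bromo-5,7,3',4'-tetra-O-benzyl-(−)-epicatechin
Conditions: NBS, CH2Cl2, −78 °C to rt
Reagents that add atoms: N-bromosuccinimide, BrN1C(=O)CCC1=O
Why: Electrophilic bromination of the benzylated flavan goes selectively to C8, which blocks that carbon so that only C6 can act as nucleophile.

Step 29
Reactants: 41 trimer thioether; 42 8-bromo nucleophile
Product: 43 protected tetramer, as 41 but with C4 of unit 3 bonded (4β) to C6 of 8-bromo-5,7,3',4'-tetra-O-benzylepicatechin in place of the arylsulfanyl group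
Conditions: 42 (5 equiv), AgBF4, 4 Å MS, THF, 0 °C to rt
Reagents that add atoms: none
Why: The thiophilic silver salt removes the arylsulfanyl group, and C6 of the bromine-capped nucleophile attacks the ring-A-stabilized C4 of unit 3 anti to the 3-hydroxyl group in a halogen-capping Friedel–Crafts coupling, which gives the 4β→6 bond.

Step 30
Reactants: 43 protected tetramer
Product: 44 epicatechin-(4β→6)-epiafzelechin-(4β→8)-epicatechin-(4β→6)-epicatechin (CNP0103636.1)
Conditions: H2 (1 atm), Pd(OH)2/C, Et3N, THF/MeOH/H2O, rt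
Reagents that add atoms: none
Why: Hydrogenolysis over Pd(OH)2/C cleaves all seventeen benzyl ethers and the aryl C–Br bond without touching any stereocenter, and triethylamine takes up the HBr so that the acid-labile interflavan bonds survive.

Compound list
1 | (S)-4-benzyloxazolidin-2-one | O=C1OC[C@H](Cc2ccccc2)N1 | starting material
2 | (benzyloxy)acetyl chloride | ClC(=O)COCc1ccccc1 | starting material
3 | N-lithio-(S)-4-benzyloxazolidin-2-one | [Li]N1[C@@H](Cc2ccccc2)COC1=O | intermediate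
4 | (S)-4-benzyl-3-[(benzyloxy)acetyl]oxazolidin-2-one | O=C(COCc1ccccc1)N1[C@@H](Cc2ccccc2)COC1=O | intermediate
5 | 3,4-bis(benzyloxy)benzaldehyde | O=Cc1ccc(OCc2ccccc2)c(OCc2ccccc2)c1 | starting material
6 | (Z)-dibutylboron enolate of 4 | CCCCB(CCCC)O/C(=C\OCc1ccccc1)N1[C@@H](Cc2ccccc2)COC1=O | intermediate
7 | (S)-4-benzyl-3-{(2S,3R)-2-(benzyloxy)-3-[3,4-bis(benzyloxy)phenyl]-3-hydroxypropanoyl}oxazolidin-2-one | O=C([C@@H](OCc1ccccc1)[C@H](O)c1ccc(OCc2ccccc2)c(OCc2ccccc2)c1)N1[C@@H](Cc2ccccc2)COC1=O | intermediate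
8 | (1R,2R)-2-(benzyloxy)-1-[3,4-bis(benzyloxy)phenyl]propane-1,3-diol | OC[C@@H](OCc1ccccc1)[C@H](O)c1ccc(OCc2ccccc2)c(OCc2ccccc2)c1 | intermediate
9 | (1R,2R)-2-(benzyloxy)-1-[3,4-bis(benzyloxy)phenyl]-3-[(tert-butyldiphenylsilyl)oxy]propan-1-ol | CC(C)(C)[Si](c1ccccc1)(c1ccccc1)OC[C@@H](OCc1ccccc1)[C@H](O)c1ccc(OCc2ccccc2)c(OCc2ccccc2)c1 | intermediate
10 | 5-iodobenzene-1,3-diol | Oc1cc(O)cc(I)c1 | starting material
11 | 1,3-bis(benzyloxy)-5-iodobenzene | Ic1cc(OCc2ccccc2)cc(OCc2ccccc2)c1 | intermediate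
12 | tert-butyl{(2R,3R)-2-(benzyloxy)-3-[3,4-bis(benzyloxy)phenyl]-3-[3,5-bis(benzyloxy)phenoxy]propoxy}diphenylsilane | CC(C)(C)[Si](c1ccccc1)(c1ccccc1)OC[C@@H](OCc1ccccc1)[C@H](Oc1cc(OCc2ccccc2)cc(OCc2ccccc2)c1)c1ccc(OCc2ccccc2)c(OCc2ccccc2)c1 | intermediate
13 | (2R,3R)-2-(benzyloxy)-3-[3,4-bis(benzyloxy)phenyl]-3-[3,5-bis(benzyloxy)phenoxy]propan-1-ol | OC[C@@H](OCc1ccccc1)[C@H](Oc1cc(OCc2ccccc2)cc(OCc2ccccc2)c1)c1ccc(OCc2ccccc2)c(OCc2ccccc2)c1 | intermediate
14 | (2S,3R)-2-(benzyloxy)-3-[3,4-bis(benzyloxy)phenyl]-3-[3,5-bis(benzyloxy)phenoxy]propanal | O=C[C@@H](OCc1ccccc1)[C@H](Oc1cc(OCc2ccccc2)cc(OCc2ccccc2)c1)c1ccc(OCc2ccccc2)c(OCc2ccccc2)c1 | intermediate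
15 | phloroglucinol (benzene-1,3,5-triol) | Oc1cc(O)cc(O)c1 | starting material
16 | 5-[(triisopropylsilyl)oxy]benzene-1,3-diol | CC(C)[Si](Oc1cc(O)cc(O)c1)(C(C)C)C(C)C | intermediate
17 | 2-iodo-5-[(triisopropylsilyl)oxy]benzene-1,3-diol | CC(C)[Si](Oc1cc(O)c(I)c(O)c1)(C(C)C)C(C)C | intermediate
18 | [3,5-bis(benzyloxy)-4-iodophenoxy]triisopropylsilane | CC(C)[Si](Oc1cc(OCc2ccccc2)c(I)c(OCc2ccccc2)c1)(C(C)C)C(C)C | intermediate
19 | {2,6-bis(benzyloxy)-4-[(triisopropylsilyl)oxy]phenyl}lithium | [Li]c1c(OCc2ccccc2)cc(O[Si](C(C)C)(C(C)C)C(C)C)cc1OCc1ccccc1 | intermediate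
20 | (2R,3R)-2-(benzyloxy)-3-[3,4-bis(benzyloxy)phenyl]-3-[3,5-bis(benzyloxy)phenoxy]-1-{2,6-bis(benzyloxy)-4-[(triisopropylsilyl)oxy]phenyl}propan-1-ol, C1 epimers | OC(c1c(OCc2ccccc2)cc(O[Si](C(C)C)(C(C)C)C(C)C)cc1OCc1ccccc1)[C@@H](OCc1ccccc1)[C@H](Oc1cc(OCc2ccccc2)cc(OCc2ccccc2)c1)c1ccc(OCc2ccccc2)c(OCc2ccccc2)c1 | intermediate
21 | C1 benzylic cation of 20 (protonated para-quinone methide) | [CH+](c1c(OCc2ccccc2)cc(O[Si](C(C)C)(C(C)C)C(C)C)cc1OCc1ccccc1)[C@@H](OCc1ccccc1)[C@H](Oc1cc(OCc2ccccc2)cc(OCc2ccccc2)c1)c1ccc(OCc2ccccc2)c(OCc2ccccc2)c1 | intermediate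
22 | 3,5,7,3',4'-penta-O-benzyl-4β-{2,6-bis(benzyloxy)-4-[(triisopropylsilyl)oxy]phenyl}-(−)-epicatechin, (2R,3R,4S) | CC(C)[Si](C(C)C)(C(C)C)Oc1cc(OCc2ccccc2)c(c(OCc2ccccc2)c1)[C@H]1c2c(OCc3ccccc3)cc(OCc3ccccc3)cc2O[C@H](c2ccc(OCc3ccccc3)c(OCc3ccccc3)c2)[C@@H]1OCc1ccccc1 | intermediate
23 | 3,5,7,3',4'-penta-O-benzyl-4β-[2,6-bis(benzyloxy)-4-hydroxyphenyl]-(−)-epicatechin | Oc1cc(OCc2ccccc2)c(c(OCc2ccccc2)c1)[C@H]1c2c(OCc3ccccc3)cc(OCc3ccccc3)cc2O[C@H](c2ccc(OCc3ccccc3)c(OCc3ccccc3)c2)[C@@H]1OCc1ccccc1 | intermediate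
24 | methyl (R)-2,3-dihydroxypropanoate (methyl (R)-glycerate) | OC[C@@H](O)C(=O)OC | starting material
25 | methyl (R)-3-[(tert-butyldiphenylsilyl)oxy]-2-hydroxypropanoate | CC(C)(C)[Si](c1ccccc1)(c1ccccc1)OC[C@@H](O)C(=O)OC | intermediate
26 | methyl (R)-2-(benzyloxy)-3-[(tert-butyldiphenylsilyl)oxy]propanoate | CC(C)(C)[Si](c1ccccc1)(c1ccccc1)OC[C@@H](OCc1ccccc1)C(=O)OC | intermediate
27 | (R)-2-(benzyloxy)-3-[(tert-butyldiphenylsilyl)oxy]-N-methoxy-N-methylpropanamide | CC(C)(C)[Si](c1ccccc1)(c1ccccc1)OC[C@@H](OCc1ccccc1)C(=O)N(C)OC | intermediate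
28 | 4-(benzyloxy)phenylmagnesium bromide | Br[Mg]c1ccc(OCc2ccccc2)cc1 | starting material
29 | bromomagnesium (2R)-2-(benzyloxy)-1-[4-(benzyloxy)phenyl]-3-[(tert-butyldiphenylsilyl)oxy]-1-[methoxy(methyl)amino]propan-1-olate (chelated tetrahedral adduct) | CC(C)(C)[Si](c1ccccc1)(c1ccccc1)OC[C@@H](OCc1ccccc1)C(O[Mg]Br)(N(C)OC)c1ccc(OCc2ccccc2)cc1 | intermediate
30 | (R)-2-(benzyloxy)-1-[4-(benzyloxy)phenyl]-3-[(tert-butyldiphenylsilyl)oxy]propan-1-one | CC(C)(C)[Si](c1ccccc1)(c1ccccc1)OC[C@@H](OCc1ccccc1)C(=O)c1ccc(OCc2ccccc2)cc1 | intermediate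
31 | (1S,2R)-2-(benzyloxy)-1-[4-(benzyloxy)phenyl]-3-[(tert-butyldiphenylsilyl)oxy]propan-1-ol | CC(C)(C)[Si](c1ccccc1)(c1ccccc1)OC[C@@H](OCc1ccccc1)[C@@H](O)c1ccc(OCc2ccccc2)cc1 | intermediate
32 | ether of 23 with the (1R,2R)-2-(benzyloxy)-1-[4-(benzyloxy)phenyl]-3-[(tert-butyldiphenylsilyl)oxy]propyl group on the phenolic oxygen | CC(C)(C)[Si](c1ccccc1)(c1ccccc1)OC[C@@H](OCc1ccccc1)[C@H](Oc1cc(OCc2ccccc2)c(c(OCc2ccccc2)c1)[C@H]1c2c(OCc3ccccc3)cc(OCc3ccccc3)cc2O[C@H](c2ccc(OCc3ccccc3)c(OCc3ccccc3)c2)[C@@H]1OCc1ccccc1)c1ccc(OCc2ccccc2)cc1 | intermediate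
33 | primary alcohol from 32, (2R,3R)-3-aryloxy-2-(benzyloxy)-3-[4-(benzyloxy)phenyl]propan-1-ol | OC[C@@H](OCc1ccccc1)[C@H](Oc1cc(OCc2ccccc2)c(c(OCc2ccccc2)c1)[C@H]1c2c(OCc3ccccc3)cc(OCc3ccccc3)cc2O[C@H](c2ccc(OCc3ccccc3)c(OCc3ccccc3)c2)[C@@H]1OCc1ccccc1)c1ccc(OCc2ccccc2)cc1 | intermediate
34 | aldehyde from 33, (2S,3R)-3-aryloxy-2-(benzyloxy)-3-[4-(benzyloxy)phenyl]propanal | O=C[C@@H](OCc1ccccc1)[C@H](Oc1cc(OCc2ccccc2)c(c(OCc2ccccc2)c1)[C@H]1c2c(OCc3ccccc3)cc(OCc3ccccc3)cc2O[C@H](c2ccc(OCc3ccccc3)c(OCc3ccccc3)c2)[C@@H]1OCc1ccccc1)c1ccc(OCc2ccccc2)cc1 | intermediate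
35 | dimethyl acetal of 34 | COC(OC)[C@@H](OCc1ccccc1)[C@H](Oc1cc(OCc2ccccc2)c(c(OCc2ccccc2)c1)[C@H]1c2c(OCc3ccccc3)cc(OCc3ccccc3)cc2O[C@H](c2ccc(OCc3ccccc3)c(OCc3ccccc3)c2)[C@@H]1OCc1ccccc1)c1ccc(OCc2ccccc2)cc1 | intermediate
36 | 3,5,7,3',4'-penta-O-benzylepicatechin-(4β→6)-(3,5,7,4'-tetra-O-benzyl-4-methoxyepiafzelechin), C4 epimers of the lower unit | COC1c2c(OCc3ccccc3)c([C@H]3c4c(OCc5ccccc5)cc(OCc5ccccc5)cc4O[C@H](c4ccc(OCc5ccccc5)c(OCc5ccccc5)c4)[C@@H]3OCc3ccccc3)c(OCc3ccccc3)cc2O[C@H](c2ccc(OCc3ccccc3)cc2)[C@@H]1OCc1ccccc1 | intermediate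
37 | (−)-epicatechin, (2R,3R) | Oc1cc(O)c2C[C@@H](O)[C@@H](c3ccc(O)c(O)c3)Oc2c1 | starting material
38 | 5,7,3',4'-tetra-O-benzyl-(−)-epicatechin | O[C@@H]1Cc2c(OCc3ccccc3)cc(OCc3ccccc3)cc2O[C@@H]1c1ccc(OCc2ccccc2)c(OCc2ccccc2)c1 | intermediate
39 | 4β-(2-ethoxyethoxy)-5,7,3',4'-tetra-O-benzyl-(−)-epicatechin, (2R,3R,4S) | c1c(OCc2ccccc2)cc(OCc2ccccc2)c2c1O[C@H](c1ccc(OCc3ccccc3)c(OCc3ccccc3)c1)[C@H](O)[C@H]2OCCOCC | intermediate
40 | 4β-[(2,6-dimethylphenyl)sulfanyl]-5,7,3',4'-tetra-O-benzyl-(−)-epicatechin | c1c(OCc2ccccc2)cc(OCc2ccccc2)c2c1O[C@H](c1ccc(OCc3ccccc3)c(OCc3ccccc3)c1)[C@H](O)[C@H]2Sc1c(C)cccc1C | intermediate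
41 | penta-O-benzylepicatechin-(4β→6)-tetra-O-benzylepiafzelechin-(4β→8)-{4β-[(2,6-dimethylphenyl)sulfanyl]-tetra-O-benzylepicatechin} | c1ccccc1COc1ccc([C@H]2Oc3cc(OCc4ccccc4)c([C@H]4c5c(OCc6ccccc6)cc(OCc6ccccc6)cc5O[C@H](c5ccc(OCc6ccccc6)c(OCc6ccccc6)c5)[C@@H]4OCc4ccccc4)c(OCc4ccccc4)c3[C@H](c3c(OCc4ccccc4)cc(OCc4ccccc4)c4c3O[C@H](c3ccc(OCc5ccccc5)c(OCc5ccccc5)c3)[C@H](O)[C@H]4Sc3c(C)cccc3C)[C@H]2OCc2ccccc2)cc1 | intermediate
42 | 8-bromo-5,7,3',4'-tetra-O-benzyl-(−)-epicatechin | Brc1c(OCc2ccccc2)cc(OCc2ccccc2)c2C[C@@H](O)[C@@H](c3ccc(OCc4ccccc4)c(OCc4ccccc4)c3)Oc12 | intermediate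
43 | penta-O-benzylepicatechin-(4β→6)-tetra-O-benzylepiafzelechin-(4β→8)-tetra-O-benzylepicatechin-(4β→6)-(8-bromo-tetra-O-benzylepicatechin) | c1ccccc1COc1ccc([C@H]2Oc3cc(OCc4ccccc4)c([C@H]4c5c(OCc6ccccc6)cc(OCc6ccccc6)cc5O[C@H](c5ccc(OCc6ccccc6)c(OCc6ccccc6)c5)[C@@H]4OCc4ccccc4)c(OCc4ccccc4)c3[C@H](c3c(OCc4ccccc4)cc(OCc4ccccc4)c4c3O[C@H](c3ccc(OCc5ccccc5)c(OCc5ccccc5)c3)[C@H](O)[C@H]4c3c(OCc4ccccc4)c(Br)c4c(c3OCc3ccccc3)C[C@@H](O)[C@@H](c3ccc(OCc5ccccc5)c(OCc5ccccc5)c3)O4)[C@H]2OCc2ccccc2)cc1 | intermediate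
44 | epicatechin-(4β→6)-epiafzelechin-(4β→8)-epicatechin-(4β→6)-epicatechin (CNP0103636.1) | Oc1ccc([C@H]2Oc3cc(O)c([C@H]4c5c(O)cc(O)cc5O[C@H](c5ccc(O)c(O)c5)[C@@H]4O)c(O)c3[C@H](c3c(O)cc(O)c4c3O[C@H](c3ccc(O)c(O)c3)[C@H](O)[C@H]4c3c(O)cc4c(c3O)C[C@@H](O)[C@@H](c3ccc(O)c(O)c3)O4)[C@H]2O)cc1 | target

Total step count: 30. Longest linear sequence: 17 steps (steps 1–4, 6–8, 12–14, 20–23, 27, 29, 30).

Steps most likely to fail

Step 13. After ionization at C4 the cation may lose the C3 proton to give an enol ether, may be captured by a second molecule before the ring closes, or may close with poor facial selectivity at C4. The fallback gives up the ring closure and makes the same C4–aryl bond on a preformed flavan. It sets out from 39 and 15: ionization of 39 with TMSOTf in THF/CH2Cl2 in the presence of excess phloroglucinol, whose three ring carbons are equivalent, should give 4β-(2,4,6-trihydroxyphenyl)-5,7,3',4'-tetra-O-benzylepicatechin F1. Silylation with chlorotriisopropylsilane and imidazole at the only unhindered (para) hydroxyl should give 4β-[2,6-dihydroxy-4-(triisopropylsilyloxy)phenyl]-5,7,3',4'-tetra-O-benzylepicatechin F2. Benzylation of the two remaining phenols and of O3 (NaH, BnBr, THF, 0 °C) then comes back to the route at 22.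

Step 6. Copper–alkoxide exchange at the hindered secondary benzylic alcohol may be slow, so that oxidation of the alcohol to the ketone and reduction of the aryl iodide take over. The fallback replaces retention by two inversions and sets out from 9. Mitsunobu esterification with 4-nitrobenzoic acid (PPh3, DIAD) should give (1S,2R)-2-(benzyloxy)-1-[3,4-bis(benzyloxy)phenyl]-3-[(tert-butyldiphenylsilyl)oxy]propyl 4-nitrobenzoate F3. Methanolysis (K2CO3 cat., MeOH) should give (1S,2R)-2-(benzyloxy)-1-[3,4-bis(benzyloxy)phenyl]-3-[(tert-butyldiphenylsilyl)oxy]propan-1-ol F4. A second Mitsunobu reaction with commercial 3,5-bis(benzyloxy)phenol (Oc1cc(OCc2ccccc2)cc(OCc2ccccc2)c1) inverts the centre again and comes back at 12.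

Step 29. Attack by the hindered, bromine-deactivated C6 of 42 may be too slow, so that the cation of unit 3 is consumed by condensation with unblocked ring A carbons of another trimer, or the arylsulfanyl group may be activated incompletely. The fallback drops the thioether and oxidizes C4 of unit 3 late; it sets out from 36 and 38. TMSOTf-mediated coupling (38 in excess) should give penta-O-benzylepicatechin-(4β→6)-tetra-O-benzylepiafzelechin-(4β→8)-tetra-O-benzylepicatechin F5, whose unit 3 keeps its C4 methylene. DDQ with 2-ethoxyethanol should oxidize this only benzylic methylene, the two interflavan methines being shielded, to the trimer with a 4β-(2-ethoxyethoxy) group on unit 3 F6. TMSOTf-mediated coupling of F6 with excess 42 comes back at 43.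

Further compounds
F1 | step 13 | 4β-(2,4,6-trihydroxyphenyl)-5,7,3',4'-tetra-O-benzyl-(−)-epicatechin | Oc1cc(O)c(c(O)c1)[C@H]1c2c(OCc3ccccc3)cc(OCc3ccccc3)cc2O[C@H](c2ccc(OCc3ccccc3)c(OCc3ccccc3)c2)[C@@H]1O
F2 | step 13 | 4β-[2,6-dihydroxy-4-(triisopropylsilyloxy)phenyl]-5,7,3',4'-tetra-O-benzyl-(−)-epicatechin | CC(C)[Si](C(C)C)(C(C)C)Oc1cc(O)c(c(O)c1)[C@H]1c2c(OCc3ccccc3)cc(OCc3ccccc3)cc2O[C@H](c2ccc(OCc3ccccc3)c(OCc3ccccc3)c2)[C@@H]1O
F3 | step 6 | (1S,2R)-2-(benzyloxy)-1-[3,4-bis(benzyloxy)phenyl]-3-[(tert-butyldiphenylsilyl)oxy]propyl 4-nitrobenzoate | CC(C)(C)[Si](c1ccccc1)(c1ccccc1)OC[C@@H](OCc1ccccc1)[C@@H](OC(=O)c1ccc(cc1)[N+](=O)[O-])c1ccc(OCc2ccccc2)c(OCc2ccccc2)c1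
F4 | step 6 | (1S,2R)-2-(benzyloxy)-1-[3,4-bis(benzyloxy)phenyl]-3-[(tert-butyldiphenylsilyl)oxy]propan-1-ol | CC(C)(C)[Si](c1ccccc1)(c1ccccc1)OC[C@@H](OCc1ccccc1)[C@@H](O)c1ccc(OCc2ccccc2)c(OCc2ccccc2)c1
F5 | step 29 | penta-O-benzylepicatechin-(4β→6)-tetra-O-benzylepiafzelechin-(4β→8)-tetra-O-benzylepicatechin | c1ccccc1COc1ccc([C@H]2Oc3cc(OCc4ccccc4)c([C@H]4c5c(OCc6ccccc6)cc(OCc6ccccc6)cc5O[C@H](c5ccc(OCc6ccccc6)c(OCc6ccccc6)c5)[C@@H]4OCc4ccccc4)c(OCc4ccccc4)c3[C@H](c3c(OCc4ccccc4)cc(OCc4ccccc4)c4c3O[C@H](c3ccc(OCc5ccccc5)c(OCc5ccccc5)c3)[C@H](O)C4)[C@H]2OCc2ccccc2)cc1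
F6 | step 29 | the same trimer with a 4β-(2-ethoxyethoxy) group on unit 3 | c1ccccc1COc1ccc([C@H]2Oc3cc(OCc4ccccc4)c([C@H]4c5c(OCc6ccccc6)cc(OCc6ccccc6)cc5O[C@H](c5ccc(OCc6ccccc6)c(OCc6ccccc6)c5)[C@@H]4OCc4ccccc4)c(OCc4ccccc4)c3[C@H](c3c(OCc4ccccc4)cc(OCc4ccccc4)c4c3O[C@H](c3ccc(OCc5ccccc5)c(OCc5ccccc5)c3)[C@H](O)[C@H]4OCCOCC)[C@H]2OCc2ccccc2)cc1
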